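**Assumption:** the target has no stereocentres, so "single enantiomer" is moot; the only stereo-elements are the two E-alkenes (geranyl C2=C3 and the stilbene), and the route controls both. 5-Iodoresorcinol is taken as a catalogue compound. The route is a plan from known reaction types and has not been run.

## Retrosynthetic overview

- No rings are formed; both arenes are bought intact and no protecting groups are used.
- Geranyl C–C bond: ortho C-alkylation of 4-iodophenol (1) with geranyl bromide (2, E-alkene purchased) gives aryl iodide 3.
- Stilbene: instead of a Wittig/HWE olefination, both alkene carbons come from a vinyl-boron linchpin. A boron-retentive Heck of 5-iodoresorcinol (4) with vinyl-Bpin (5) gives E-alkenylboronate 6.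
- Final bond: stereoretentive Suzuki coupling of 3 and 6 gives schweinfurthin I (7).

## Route

**Step 1**
Reactants: 1, 4-iodophenol; 2, geranyl bromide [(2E)-1-bromo-3,7-dimethylocta-2,6-diene]
Product: 3, 2-[(2E)-3,7-dimethylocta-2,6-dien-1-yl]-4-iodophenol
Conditions: NaH (1.0 equiv per phenol), PhMe, 0 °C → rt, 16 h; 1 used in excess (1.5 equiv vs 2); neutral work-up (aq NH4Cl)
Reagents that add atoms: none beyond the reactants (2, CC(C)=CCC/C(C)=C/CBr, supplies the C10 chain)
Why: Ortho C-alkylation of a tight sodium phenoxide ion pair in a non-polar solvent (Claisen-type phenoxide C-allylation); the para position is blocked by iodine, and SN2 attack at the primary allylic carbon leaves the purchased E-alkene untouched.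

**Step 2**
Reactants: 4, 5-iodoresorcinol (5-iodobenzene-1,3-diol); 5, vinylboronic acid pinacol ester (2.0 equiv)
Product: 6, 5-[(E)-2-(4,4,5,5-tetramethyl-1,3,2-dioxaborolan-2-yl)ethenyl]benzene-1,3-diol
Conditions: Pd[P(t-Bu)3]2 (5 mol %), i-Pr2NH (3 equiv), anhydrous 1,4-dioxane, 80 °C, Ar; strip excess 5 under vacuum, short silica plug
Reagents that add atoms: none beyond the reactants (5, C=CB1OC(C)(C)C(C)(C)O1, supplies CH=CH–Bpin)
Why: Boron-retentive Mizoroki–Heck reaction; with an amine base and no water or oxygen base, transmetalation is shut down, the aryl group adds to the unsubstituted vinyl carbon, and syn β-hydride elimination gives the E-alkenylboronate.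

**Step 3**
Reactants: 3, 2-geranyl-4-iodophenol (1.0 equiv); 6, E-alkenylboronate (1.2 equiv)
Product: 7, schweinfurthin I, 5-[(E)-2-{3-[(2E)-3,7-dimethylocta-2,6-dien-1-yl]-4-hydroxyphenyl}ethenyl]benzene-1,3-diol
Conditions: Pd(dppf)Cl2·CH2Cl2 (5 mol %), K3PO4 (5 equiv), degassed THF/H2O 4:1, 60 °C, dark; work-up with aq NH4Cl to pH 6–7 (no strong acid)
Reagents that add atoms: none beyond the reactants
Why: Suzuki–Miyaura coupling of an alkenyl-Bpin with an aryl iodide proceeds with retention of alkene geometry, so the E-stilbene comes directly from 6; the basic, non-acidic conditions leave the ortho-geranylphenol uncyclised and the free phenols are tolerated as phenoxides.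

## Compound list

1 | 4-iodophenol | Oc1ccc(I)cc1 | starting material
2 | geranyl bromide, (2E)-1-bromo-3,7-dimethylocta-2,6-diene | CC(C)=CCC/C(C)=C/CBr | starting material
3 | 2-[(2E)-3,7-dimethylocta-2,6-dien-1-yl]-4-iodophenol | CC(C)=CCC/C(C)=C/Cc1cc(I)ccc1O | intermediate
4 | 5-iodoresorcinol (5-iodobenzene-1,3-diol) | Oc1cc(O)cc(I)c1 | starting material
5 | vinylboronic acid pinacol ester | C=CB1OC(C)(C)C(C)(C)O1 | starting material
6 | 5-[(E)-2-(pinacolboryl)ethenyl]benzene-1,3-diol | Oc1cc(O)cc(/C=C/B2OC(C)(C)C(C)(C)O2)c1 | intermediate
7 | schweinfurthin I | CC(C)=CCC/C(C)=C/Cc1cc(/C=C/c2cc(O)cc(O)c2)ccc1O | target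

## Summary

**Total steps:** 3
**Longest linear sequence:** 2 (1 → 3 → 7, or 4 → 6 → 7)

**Steps most likely to fail, most risky first:**

1. **Step 2 (boron-retentive Heck on an unprotected resorcinol).** Risks are Suzuki-type loss of boron, double arylation and handling of the polar diol boronate. Fallback: build the E-alkenylboronate by alkyne hydrometalation instead. Bis-TBS-protect 4, Sonogashira with TMS-acetylene, desilylate the alkyne, then Cp2Zr(H)Cl-catalysed syn-hydroboration with HBpin; couple with 3 and remove TBS with TBAF.

2. **Step 1 (direct ortho C-geranylation).** Risks are competing O-alkylation, 2,6-dialkylation and a modest yield. Fallback: switch from phenoxide alkylation to aryl-metal allylation. MOM-protect 2-bromo-4-chlorophenol, do selective Br–Li exchange (n-BuLi, −78 °C), transmetalate to copper (CuBr·SMe2) and add 2. Use the resulting aryl chloride in the Suzuki step with XPhos-Pd, then remove MOM with TsOH/MeOH.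

3. **Step 3 (Suzuki with three free phenols).** Risks are slow oxidative addition to the iodophenoxide, protodeboronation of 6, and air or light sensitivity of the product. Fallback: abandon the cross-coupling union for a carbonyl olefination. TBS-protect 3, convert to the aldehyde (i-PrMgCl·LiCl, then DMF), run an HWE with diethyl 3,5-bis(TBSO)benzylphosphonate (E-selective), and deprotect globally with TBAF.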